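Whatever Sbt is left in this flask, Wednesday's, can go two ways: with Ctl to Prd, or with Prd to Sid. Is that leftover worth waiting for, or should the next run change its Ctl?

common to all: Sbt 20 mM (fed, over 2.0 h)
- Wednesday's: Ctl 2 µM; the very flask that is asked about, followed so far
- Saturday's: Ctl 4 µM; run made earlier
- flask: Ctl 2.0 µM; time 6.0 d

| run | time / d | Prd / % |
|---|---|---|
| Wednesday's | 0.333 | 36 |
| Wednesday's | 0.833 | 32 |
| Wednesday's | 1.67 | 30 |
| Wednesday's | 2.50 | 32 |
| Saturday's | 0.500 | 50 |
| Saturday's | 1.67 | 52 |
| Saturday's | 2.50 | 44 |
| Saturday's | 4.00 | 47 |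

(each reading ± 2 percentage points)

- percent here means Sbt units held: one Sid counts as two
- the numbers in the tables scatter by 2 percentage points (one standard deviation)
- steps thought possible: Sbt + Prd -> Sid; Sbt + Ctl -> Prd + Ctl
- the reaction counts as stopped when no species that holds the Sbt changes by six tenths of a point or more over the second half of the time

1. why nothing more happens at 6.0 d, or that something still does (all of Sbt has reacted / it is still moving)
2. amount of Prd at 6.0 d, in percent of the Sbt charged

Wednesday's readings stay between 30% and 36% from 0.333 d on, with a scatter of 2 percentage points, and average 32.5%. Saturday's run, with 4 µM of Ctl against 2 µM, averages 48.2%. Waiting shows us little, so we look at Ctl.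

We work in logarithms. Let n, the apparent order of the Prd yield in Ctl at this Sbt charge and feed, be the powers of ten gained in Prd per power of ten of Ctl. Our two averages give n = 0.570, which is below one. On that slope, a next run at 8.00 µM of Ctl should give about 71.6% Prd. That is the run we would charge, and we would not spend the days on this flask.

The forecast for this flask is all of Sbt has reacted, with Prd at 32% at 6.0 d, on the ground that “Sbt is used up within about 0.3 d”.

This flask gives all of Sbt has reacted: Sbt, the limiting reagent, stands at 0%, and Prd at 30.6%.

    Sbt + Prd → Sid (k = 0.00520 L mol⁻¹ s⁻¹)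
    Sbt + Ctl → Prd + Ctl, rate k2*[Sbt]^2*[Ctl]/(1 + ([Sbt]/Kh2)^2) (16.0 mM, k = 5100 L² mol⁻² s⁻¹)

At 0.106 d in this flask, the step to Prd uses Sbt 2.8 times as fast as the step to Sid. At 6.00 d the neighbour flask with 8.00 µM of Ctl holds 60.2% Prd, not our 71.6%, a slope from this flask to that one of 0.488 against n of 0.570.

The data are simulated for an exercise, noise included.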